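The unit B lactone ring (C1', O2', C3', C4', C4a', C8a') has O2' between the carbonyl C1' and the secondary stereocentre C3'. The route therefore cuts at O2', which leads back to the C1'–C3' bond of a trans-2,3-dimethylindan-1-one. One Baeyer–Villiger oxidation expands the five-membered ketone to the six-membered lactone and carries C3' and C4' through unchanged. Its substrate is the complete dimer: ring A as the open-chain triacetate, the CH(CH3) linker already configured, and the ring B indanone with both phenols as triflates rather than acyl groups, so that aryl migration is suppressed. The quinone methide of unit A is closed last by formylation at C8a.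

Key step: step 20

Remarks on the chemistry
- Unit A atoms are unprimed, unit B atoms primed; the linker is CH(CH3) between C7 and C7'.
- The linker keeps one spatial arrangement from step 16 onward; its CIP label changes (S, R, S, …, R in the target) only because the O-substituents change the priorities.
- A species made in one operation and consumed by a reagent added later in the same flask is numbered as a non-isolated intermediate; species that only await aqueous work-up are not.
- In steps 5 and 16 the catalyst antipode is the one that gives the stated configuration; this is fixed on the first run by correlation (step 5) and by comparing the two diastereomers (step 16).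

Step 1
Reactants: 1 1-bromo-3,5-dimethoxybenzene
Product: 2 2-bromo-4,6-dimethoxybenzaldehyde
Conditions: POCl3, DMF, 0 → 90 °C; aq. NaOAc
Reagents that add atoms: N,N-dimethylformamide CN(C)C=O; water O
Why: Vilsmeier–Haack formylation attacks the carbon para to one methoxy and ortho to the other, next to bromine, which places the future C5/C5' methyl carbon.

Step 2
Reactants: 2 2-bromo-4,6-dimethoxybenzaldehyde
Product: 3 1-bromo-3,5-dimethoxy-2-methylbenzene
Conditions: Et3SiH, TFA, CH2Cl2, 0 °C → rt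
Reagents that add atoms: none
Why: Ionic hydrogenation: the benzylic cation stabilised by the ortho and para methoxy groups takes hydride twice from the silane, so CHO becomes CH3 and the aryl bromide is untouched.

Step 3
Reactants: 3 1-bromo-3,5-dimethoxy-2-methylbenzene
Product: 4 5-bromo-4-methylbenzene-1,3-diol
Conditions: BBr3, CH2Cl2, −78 °C → rt; H2O
Reagents that add atoms: none
Why: Lewis-acid ether cleavage on a simple arene frees both phenols, so that each branch can carry the protecting group it needs.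

Step 4
Reactants: 4 5-bromo-4-methylbenzene-1,3-diol
Product: 5 1,5-bis(benzyloxy)-3-bromo-2-methylbenzene
Conditions: BnBr, K2CO3, DMF, 60 °C
Reagents that add atoms: benzyl bromide BrCc1ccccc1
Why: Williamson etherification; benzyl ethers tolerate the organolithium, Rh and Pd steps and leave later by neutral hydrogenolysis.

Step 5
Reactants: 5 1,5-bis(benzyloxy)-3-bromo-2-methylbenzene; 6 ethyl (E)-but-2-enoate
Product: 10 (R)-3-[3,5-bis(benzyloxy)-2-methylphenyl]butanoic acid, via aryllithium 7 (not isolated), via lithium aryl(trimethoxy)borate 8 (not isolated), via ethyl ester 9 (not isolated)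
Conditions: n-BuLi, THF, −78 °C; B(OMe)3, → rt; Rh(acac)(C2H4)2 (3 mol %), (S)-BINAP, 6, dioxane/H2O, 100 °C; LiOH, MeOH/H2O, 60 °C; HCl
Reagents that add atoms: lithium hydroxide [Li+].[OH-]
Why: Hayashi–Miyaura Rh-catalysed asymmetric 1,4-addition of the in situ aryl borate to the crotonate sets the benzylic centre (future C4') under ligand control, and saponification in the same pot gives the acid.

Step 6
Reactants: 10 (R)-3-[3,5-bis(benzyloxy)-2-methylphenyl]butanoic acid
Product: 11 (R)-5,7-bis(benzyloxy)-3,4-dimethylindan-1-one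
Conditions: TFAA, CH2Cl2, 0 °C → rt
Reagents that add atoms: none
Why: Intramolecular Friedel–Crafts acylation through the mixed trifluoroacetic anhydride closes onto the only free ortho carbon, which has one ortho and one para benzyloxy group, under conditions too mild to cleave benzyl ethers.

Step 7
Reactants: 11 (R)-5,7-bis(benzyloxy)-3,4-dimethylindan-1-one
Product: 13 (2R,3R)-5,7-bis(benzyloxy)-2,3,4-trimethylindan-1-one, via lithium enolate 12 (not isolated)
Conditions: LiHMDS, THF, −78 °C; MeI, −78 → 0 °C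
Reagents that add atoms: iodomethane CI
Why: Enolate alkylation: MeI adds to the enolate face opposite the C3 methyl and gives the trans-2,3-dimethyl ketone, which is also the thermodynamic epimer, so C2 (future C3') is set by C3.

Step 8
Reactants: 13 (2R,3R)-5,7-bis(benzyloxy)-2,3,4-trimethylindan-1-one
Product: 14 (2R,3R)-5,7-bis(benzyloxy)-6-bromo-2,3,4-trimethylindan-1-one
Conditions: NBS, MeCN, 0 °C → rt
Reagents that add atoms: N-bromosuccinimide BrN1C(=O)CCC1=O
Why: Electrophilic aromatic bromination can only occur at C6, the single unsubstituted ring carbon, which lies between the two benzyloxy groups.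

Step 9
Reactants: 4 5-bromo-4-methylbenzene-1,3-diol
Product: 15 1-bromo-3,5-bis(methoxymethoxy)-2-methylbenzene
Conditions: MOMCl, i-Pr2NEt, CH2Cl2, 0 °C → rt
Reagents that add atoms: chloromethyl methyl ether COCCl
Why: Acetal protection of both phenols; the two MOM ethers later direct lithiation to the carbon between them and come off under conditions that leave benzyl ethers alone.

Step 10
Reactants: 15 1-bromo-3,5-bis(methoxymethoxy)-2-methylbenzene; 16 (2S,3S)-2,3-dimethyloxirane
Product: 18 (2S,3S)-3-[3,5-bis(methoxymethoxy)-2-methylphenyl]butan-2-ol, via arylmagnesium bromide 17 (not isolated)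
Conditions: Mg, THF, 50 °C; CuI (10 mol %), 16, −30 → 0 °C
Reagents that add atoms: none
Why: Copper-catalysed Grignard opening of the C2-symmetric trans-epoxide is an SN2 reaction with inversion at the attacked carbon, so the benzylic centre (future C4) comes from the epoxide; the carbinol centre is still the wrong epimer.

Step 11
Reactants: 18 (2S,3S)-3-[3,5-bis(methoxymethoxy)-2-methylphenyl]butan-2-ol
Product: 20 (2R,3S)-3-[3,5-bis(methoxymethoxy)-2-methylphenyl]butan-2-ol, via 4-nitrobenzoate ester 19 (not isolated)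
Conditions: PPh3, DIAD, 4-nitrobenzoic acid, THF, 0 °C → rt; then K2CO3, MeOH
Reagents that add atoms: 4-nitrobenzoic acid OC(=O)c1ccc(cc1)[N+](=O)[O-]
Why: Mitsunobu esterification inverts the carbinol carbon (future C3) by SN2 displacement of the oxyphosphonium group, and methanolysis returns the alcohol in the threo arrangement of the citrinin series.

Step 12
Reactants: 20 (2R,3S)-3-[3,5-bis(methoxymethoxy)-2-methylphenyl]butan-2-ol
Product: 22 1-{4-[(2S,3R)-3-hydroxybutan-2-yl]-2,6-bis(methoxymethoxy)-3-methylphenyl}ethan-1-one, via dilithiated arene 21 (not isolated)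
Conditions: n-BuLi (2.3 equiv), TMEDA, THF, 0 °C; N-methoxy-N-methylacetamide, −78 → 0 °C; H2O
Reagents that add atoms: N-methoxy-N-methylacetamide CON(C)C(C)=O
Why: Directed ortho-metalation: after the alkoxide forms, the second equivalent of base lithiates the carbon between the two MOM ethers (future C7), and Weinreb acylation stops at the methyl ketone that holds both linker carbons.

Step 13
Reactants: 22 1-{4-[(2S,3R)-3-hydroxybutan-2-yl]-2,6-bis(methoxymethoxy)-3-methylphenyl}ethan-1-one
Product: 23 N'-(1-{4-[(2S,3R)-3-hydroxybutan-2-yl]-2,6-bis(methoxymethoxy)-3-methylphenyl}ethylidene)-4-methylbenzenesulfonohydrazide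
Conditions: TsNHNH2, MeOH, 60 °C
Reagents that add atoms: 4-methylbenzenesulfonohydrazide Cc1ccc(cc1)S(=O)(=O)NN
Why: Hydrazone condensation turns the ketone into a stable diazo precursor for the carbene coupling.

Step 14
Reactants: 14 (2R,3R)-5,7-bis(benzyloxy)-6-bromo-2,3,4-trimethylindan-1-one; 23 N'-(1-{4-[(2S,3R)-3-hydroxybutan-2-yl]-2,6-bis(methoxymethoxy)-3-methylphenyl}ethylidene)-4-methylbenzenesulfonohydrazide
Product: 24 (2R,3R)-5,7-bis(benzyloxy)-6-(1-{4-[(2S,3R)-3-hydroxybutan-2-yl]-2,6-bis(methoxymethoxy)-3-methylphenyl}ethenyl)-2,3,4-trimethylindan-1-one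
Conditions: Pd2(dba)3 (2.5 mol %), XPhos (10 mol %), LiOt-Bu (3.5 equiv), 1,4-dioxane, 100 °C
Reagents that add atoms: none
Why: Barluenga coupling: base converts the tosylhydrazone to a diazo compound, the aryl–Pd species from 14 forms a Pd carbene, and aryl migration followed by β-hydride elimination from the methyl group gives the 1,1-diarylethene without any organometallic that would attack the indanone carbonyl.

Step 15
Reactants: 24 (2R,3R)-5,7-bis(benzyloxy)-6-(1-{4-[(2S,3R)-3-hydroxybutan-2-yl]-2,6-bis(methoxymethoxy)-3-methylphenyl}ethenyl)-2,3,4-trimethylindan-1-one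
Product: 25 (2R,3R)-5,7-bis(benzyloxy)-6-(1-{2,6-dihydroxy-4-[(2S,3R)-3-hydroxybutan-2-yl]-3-methylphenyl}ethenyl)-2,3,4-trimethylindan-1-one
Conditions: HCl (1.25 M in MeOH), 40 °C; NaHCO3
Reagents that add atoms: none
Why: Acid-catalysed acetal exchange removes both MOM groups as dimethoxymethane while the benzyl ethers stay, so only ring A has free ortho hydroxyls; the congested alkene protonates reversibly and should be recovered on neutralisation.

Step 16
Reactants: 25 (2R,3R)-5,7-bis(benzyloxy)-6-(1-{2,6-dihydroxy-4-[(2S,3R)-3-hydroxybutan-2-yl]-3-methylphenyl}ethenyl)-2,3,4-trimethylindan-1-one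
Product: 26 (2R,3R)-5,7-bis(benzyloxy)-6-[(1S)-1-{2,6-dihydroxy-4-[(2S,3R)-3-hydroxybutan-2-yl]-3-methylphenyl}ethyl]-2,3,4-trimethylindan-1-one
Conditions: TRIP phosphoric acid (10 mol %), diethyl 2,6-dimethyl-1,4-dihydropyridine-3,5-dicarboxylate (1.5 equiv), CH2Cl2, rt
Reagents that add atoms: none
Why: Organocatalytic asymmetric transfer hydrogenation of a 2-(1-arylvinyl)phenol: the chiral phosphoric acid protonates the alkene to the ring A ortho-quinone methide, which stays hydrogen-bonded to the phosphate, and the Hantzsch ester delivers hydride to one face, setting the linker centre under catalyst control (ring B cannot form such an intermediate, and the two ring A hydroxyls are related by local symmetry and give the same sense).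

Step 17
Reactants: 26 (2R,3R)-5,7-bis(benzyloxy)-6-[(1S)-1-{2,6-dihydroxy-4-[(2S,3R)-3-hydroxybutan-2-yl]-3-methylphenyl}ethyl]-2,3,4-trimethylindan-1-one
Product: 27 (2R,3R)-6-[(1S)-1-{2,6-diacetoxy-4-[(2S,3R)-3-acetoxybutan-2-yl]-3-methylphenyl}ethyl]-5,7-bis(benzyloxy)-2,3,4-trimethylindan-1-one
Conditions: Ac2O, pyridine, DMAP (cat.), CH2Cl2, rt
Reagents that add atoms: acetic anhydride CC(=O)OC(C)=O
Why: DMAP-catalysed acylation caps the two ring A phenols and the C3 alcohol, making ring A inert to peracid and to acid.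

Step 18
Reactants: 27 (2R,3R)-6-[(1S)-1-{2,6-diacetoxy-4-[(2S,3R)-3-acetoxybutan-2-yl]-3-methylphenyl}ethyl]-5,7-bis(benzyloxy)-2,3,4-trimethylindan-1-one
Product: 28 (2R,3R)-6-[(1R)-1-{2,6-diacetoxy-4-[(2S,3R)-3-acetoxybutan-2-yl]-3-methylphenyl}ethyl]-5,7-dihydroxy-2,3,4-trimethylindan-1-one
Conditions: H2 (1 atm), 10% Pd/C, EtOAc, rt
Reagents that add atoms: none
Why: Catalytic hydrogenolysis cleaves the two benzyl ethers under neutral conditions that spare acetates, the hindered aryl ketone and the linker.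

Step 19
Reactants: 28 (2R,3R)-6-[(1R)-1-{2,6-diacetoxy-4-[(2S,3R)-3-acetoxybutan-2-yl]-3-methylphenyl}ethyl]-5,7-dihydroxy-2,3,4-trimethylindan-1-one
Product: 29 (2R,3R)-6-[(1S)-1-{2,6-diacetoxy-4-[(2S,3R)-3-acetoxybutan-2-yl]-3-methylphenyl}ethyl]-2,3,4-trimethyl-1-oxoindane-5,7-diyl bis(trifluoromethanesulfonate)
Conditions: Tf2O, pyridine, CH2Cl2, −20 → 0 °C
Reagents that add atoms: trifluoromethanesulfonic anhydride O=S(=O)(OS(=O)(=O)C(F)(F)F)C(F)(F)F
Why: O-Sulfonylation of the two ring B phenols puts strong acceptor groups ortho and para to the ketone-bearing carbon C8a', which is the electronic setting the oxidation needs.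

Step 20
Reactants: 29 (2R,3R)-6-[(1S)-1-{2,6-diacetoxy-4-[(2S,3R)-3-acetoxybutan-2-yl]-3-methylphenyl}ethyl]-2,3,4-trimethyl-1-oxoindane-5,7-diyl bis(trifluoromethanesulfonate)
Product: 30 (3R,4S)-7-[(1S)-1-{2,6-diacetoxy-4-[(2S,3R)-3-acetoxybutan-2-yl]-3-methylphenyl}ethyl]-3,4,5-trimethyl-1-oxoisochromane-6,8-diyl bis(trifluoromethanesulfonate)
Conditions: m-CPBA (3 equiv), TFA (1 equiv), CH2Cl2, 0 °C → rt
Reagents that add atoms: 3-chloroperoxybenzoic acid OOC(=O)c1cccc(Cl)c1
Why: Baeyer–Villiger oxidation: the peracid adds to C1' to give the Criegee adduct, and the C1'–C3' bond, antiperiplanar to the breaking O–O bond, migrates to oxygen as 3-chlorobenzoate leaves. The closest precedent is the peracid or monooxygenase oxidation of 2-alkylindan-1-ones to 3-alkyl-3,4-dihydroisocoumarins. The six-membered lactone (C1', O2', C3', C4', C4a', C8a') arises by ring expansion of the five-membered ketone through this 1,2-shift, not by a separate cyclisation, and the shift forms the C1'–O2' and O2'–C3' bonds. No stereocentre is created: C3' migrates with retention and C4' is not involved, so the trans relationship from step 7 is carried over. The step needs migration of the secondary alkyl carbon C3' in preference to the aryl carbon C8a'; the triflates ortho and para to C8a' are net acceptors (acyloxy groups would still be π-donors), so the aryl carbon cannot support the positive charge that its migration requires. The acetates, the triflates and the acylated ring A are inert to peracid.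

Step 21
Reactants: 30 (3R,4S)-7-[(1S)-1-{2,6-diacetoxy-4-[(2S,3R)-3-acetoxybutan-2-yl]-3-methylphenyl}ethyl]-3,4,5-trimethyl-1-oxoisochromane-6,8-diyl bis(trifluoromethanesulfonate)
Product: 31 (3R,4S)-7-[(1S)-1-{2,6-dihydroxy-4-[(2S,3R)-3-hydroxybutan-2-yl]-3-methylphenyl}ethyl]-6,8-dihydroxy-3,4,5-trimethylisochroman-1-one
Conditions: Et4NOH (aq.), 1,4-dioxane, rt, Ar; then 1 M HCl
Reagents that add atoms: none
Why: Hydroxide cleaves the three acetates (acyl–O) and the two activated aryl triflates (S–O); the lactone, opened reversibly in base, re-forms on acidification, and no stereocentre is acidic.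

Step 22
Reactants: 31 (3R,4S)-7-[(1S)-1-{2,6-dihydroxy-4-[(2S,3R)-3-hydroxybutan-2-yl]-3-methylphenyl}ethyl]-6,8-dihydroxy-3,4,5-trimethylisochroman-1-one
Product: 33 dicitrinone H, via cyclic ethyl acetal 32 (not isolated)
Conditions: HC(OEt)3, TsOH (cat.), rt; then dilute HCl, THF
Reagents that add atoms: triethyl orthoformate CCOC(OCC)OCC
Why: Acid-mediated orthoformate formylation (the citrinin endgame) attacks C8a, the only unsubstituted aromatic carbon in the molecule; the C3 hydroxyl traps the formyl carbon as the cyclic acetal, and loss of ethanol gives the conjugated quinone methide without touching C3 or C4.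

Compound list
1 | 1-bromo-3,5-dimethoxybenzene | COc1cc(Br)cc(OC)c1 | starting material
2 | 2-bromo-4,6-dimethoxybenzaldehyde | COc1cc(Br)c(C=O)c(OC)c1 | intermediate
3 | 1-bromo-3,5-dimethoxy-2-methylbenzene | COc1cc(Br)c(C)c(OC)c1 | intermediate
4 | 5-bromo-4-methylbenzene-1,3-diol | Oc1cc(Br)c(C)c(O)c1 | intermediate
5 | 1,5-bis(benzyloxy)-3-bromo-2-methylbenzene | Cc1c(Br)cc(OCc2ccccc2)cc1OCc3ccccc3 | intermediate
6 | ethyl (E)-but-2-enoate (ethyl crotonate) | CCOC(=O)/C=C/C | starting material
7 | [3,5-bis(benzyloxy)-2-methylphenyl]lithium | [Li]c1cc(OCc2ccccc2)cc(OCc3ccccc3)c1C | intermediate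
8 | lithium [3,5-bis(benzyloxy)-2-methylphenyl]trimethoxyborate | [Li+].CO[B-](OC)(OC)c1cc(OCc2ccccc2)cc(OCc3ccccc3)c1C | intermediate
9 | ethyl (R)-3-[3,5-bis(benzyloxy)-2-methylphenyl]butanoate | CCOC(=O)C[C@@H](C)c1cc(OCc2ccccc2)cc(OCc3ccccc3)c1C | intermediate
10 | (R)-3-[3,5-bis(benzyloxy)-2-methylphenyl]butanoic acid | OC(=O)C[C@@H](C)c1cc(OCc2ccccc2)cc(OCc3ccccc3)c1C | intermediate
11 | (R)-5,7-bis(benzyloxy)-3,4-dimethylindan-1-one | c1c(OCc3ccccc3)c(C)c2c(c1OCc4ccccc4)C(=O)C[C@H]2C | intermediate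
12 | lithium enolate of 11 (O–Li on C1, C1=C2) | c1c(OCc3ccccc3)c(C)c2c(c1OCc4ccccc4)C(O[Li])=C[C@H]2C | intermediate
13 | (2R,3R)-5,7-bis(benzyloxy)-2,3,4-trimethylindan-1-one (trans) | c1c(OCc3ccccc3)c(C)c2c(c1OCc4ccccc4)C(=O)[C@H](C)[C@H]2C | intermediate
14 | (2R,3R)-5,7-bis(benzyloxy)-6-bromo-2,3,4-trimethylindan-1-one | Brc1c(OCc3ccccc3)c(C)c2c(c1OCc4ccccc4)C(=O)[C@H](C)[C@H]2C | intermediate
15 | 1-bromo-3,5-bis(methoxymethoxy)-2-methylbenzene | COCOc1cc(Br)c(C)c(OCOC)c1 | intermediate
16 | (2S,3S)-2,3-dimethyloxirane (trans-2,3-epoxybutane) | C[C@@H]1O[C@H]1C | starting material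
17 | [3,5-bis(methoxymethoxy)-2-methylphenyl]magnesium bromide | COCOc1cc([Mg]Br)c(C)c(OCOC)c1 | intermediate
18 | (2S,3S)-3-[3,5-bis(methoxymethoxy)-2-methylphenyl]butan-2-ol | COCOc1cc([C@H](C)[C@H](C)O)c(C)c(OCOC)c1 | intermediate
19 | (2R,3S)-3-[3,5-bis(methoxymethoxy)-2-methylphenyl]butan-2-yl 4-nitrobenzoate | COCOc1cc([C@H](C)[C@@H](C)OC(=O)c2ccc(cc2)[N+](=O)[O-])c(C)c(OCOC)c1 | intermediate
20 | (2R,3S)-3-[3,5-bis(methoxymethoxy)-2-methylphenyl]butan-2-ol | COCOc1cc([C@H](C)[C@@H](C)O)c(C)c(OCOC)c1 | intermediate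
21 | lithium (2R,3S)-3-[4-lithio-3,5-bis(methoxymethoxy)-2-methylphenyl]butan-2-olate | COCOc1cc([C@H](C)[C@@H](C)O[Li])c(C)c(OCOC)c1[Li] | intermediate
22 | 1-{4-[(2S,3R)-3-hydroxybutan-2-yl]-2,6-bis(methoxymethoxy)-3-methylphenyl}ethan-1-one | COCOc1cc([C@H](C)[C@@H](C)O)c(C)c(OCOC)c1C(C)=O | intermediate
23 | N-tosylhydrazone of 22 | COCOc1cc([C@H](C)[C@@H](C)O)c(C)c(OCOC)c1C(C)=NNS(=O)(=O)c2ccc(C)cc2 | intermediate
24 | 1,1-diarylethene: ring A with two MOM ethers and free C3 alcohol; ring B as the (2R,3R)-bis(benzyloxy)indanone joined at C6 | COCOc1cc([C@H](C)[C@@H](C)O)c(C)c(OCOC)c1C(=C)c1c(OCc3ccccc3)c(C)c2c(c1OCc4ccccc4)C(=O)[C@H](C)[C@H]2C | intermediate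
25 | 1,1-diarylethene with free ring A phenols (ring B still dibenzylated) | Oc1cc([C@H](C)[C@@H](C)O)c(C)c(O)c1C(=C)c1c(OCc3ccccc3)c(C)c2c(c1OCc4ccccc4)C(=O)[C@H](C)[C@H]2C | intermediate
26 | diarylethane, linker (S); ring A triol, ring B bis(benzyloxy)indanone | Oc1cc([C@H](C)[C@@H](C)O)c(C)c(O)c1[C@H](C)c1c(OCc3ccccc3)c(C)c2c(c1OCc4ccccc4)C(=O)[C@H](C)[C@H]2C | intermediate
27 | diarylethane, linker (S); ring A triacetate, ring B bis(benzyloxy)indanone | CC(=O)Oc1cc([C@H](C)[C@@H](C)OC(C)=O)c(C)c(OC(C)=O)c1[C@H](C)c1c(OCc3ccccc3)c(C)c2c(c1OCc4ccccc4)C(=O)[C@H](C)[C@H]2C | intermediate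
28 | diarylethane, linker (R) by CIP (same geometry); ring A triacetate, ring B 5,7-dihydroxyindanone | CC(=O)Oc1cc([C@H](C)[C@@H](C)OC(C)=O)c(C)c(OC(C)=O)c1[C@H](C)c1c(O)c(C)c2c(c1O)C(=O)[C@H](C)[C@H]2C | intermediate
29 | key-step precursor: ring A triacetate, linker (S), ring B (2R,3R)-trans-2,3-dimethylindan-1-one 5,7-bis(triflate) | CC(=O)Oc1cc([C@H](C)[C@@H](C)OC(C)=O)c(C)c(OC(C)=O)c1[C@H](C)c1c(OS(=O)(=O)C(F)(F)F)c(C)c2c(c1OS(=O)(=O)C(F)(F)F)C(=O)[C@H](C)[C@H]2C | intermediate
30 | key-step product: ring A triacetate, linker (S), unit B (3R,4S)-lactone 6',8'-bis(triflate) | CC(=O)Oc1cc([C@H](C)[C@@H](C)OC(C)=O)c(C)c(OC(C)=O)c1[C@H](C)c1c(OS(=O)(=O)C(F)(F)F)c(C)c2c(c1OS(=O)(=O)C(F)(F)F)C(=O)O[C@H](C)[C@H]2C | intermediate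
31 | (3R,4S)-7-[(1S)-1-{2,6-dihydroxy-4-[(2S,3R)-3-hydroxybutan-2-yl]-3-methylphenyl}ethyl]-6,8-dihydroxy-3,4,5-trimethylisochroman-1-one | Oc1cc([C@H](C)[C@@H](C)O)c(C)c(O)c1[C@H](C)c1c(O)c(C)c2c(c1O)C(=O)O[C@H](C)[C@H]2C | intermediate
32 | (3R,4S)-7-{(1S)-1-[(3R,4S)-1-ethoxy-6,8-dihydroxy-3,4,5-trimethylisochroman-7-yl]ethyl}-6,8-dihydroxy-3,4,5-trimethylisochroman-1-one (both C1 epimers) | CCOC1O[C@H](C)[C@@H](C)c2c(C)c(O)c([C@H](C)c3c(O)c(C)c4c(c3O)C(=O)O[C@H](C)[C@H]4C)c(O)c12 | intermediate
33 | dicitrinone H: unit A (3R,4S) quinone methide, linker (R), unit B (3'R,4'S) lactone | CC1=C2C(=CO[C@H](C)[C@H]2C)C(=O)C([C@H](C)c2c(O)c(C)c3c(c2O)C(=O)O[C@H](C)[C@H]3C)=C1O | target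

Total step count: 22. Longest linear sequence: 17 steps (steps 1–3, 4–8, 14–22; the ring A branch, steps 1–3, 9–13, 14–22, is equally long).

Steps most likely to fail

Step 20. The aryl carbon C8a' may migrate in competition with C3', or the hindered ketone may not take up the peracid. The fallback sets out from 29 and avoids a migration altogether. Soft enolisation (TBSOTf, Et3N, CH2Cl2, 0 °C) gives the silyl enol ether F3. Ozonolysis (O3, CH2Cl2/MeOH, −78 °C; Me2S) cleaves its C1'=C3' double bond to the keto acid F4, with the carboxylic acid on C8a' and a methyl ketone at C3'. Felkin–Anh reduction of the ketone (NaBH4, CeCl3, MeOH, −78 °C), with hydride anti to the aryl group, gives the threo hydroxy acid F5. F5 lactonises on acidic work-up and the route is rejoined at 30.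

Step 16. Hydride transfer to the tetra-ortho-substituted quinone methide may show poor facial discrimination. The fallback sets out from 25 and gives up catalyst control. Ionic hydrogenation (Et3SiH, TFA, CH2Cl2, −20 °C) reduces the alkene to 26 together with its linker epimer F2. The two are diastereomers and are separated by preparative HPLC, and 26 re-enters at step 17.

Step 14. Oxidative addition at the di-ortho-alkoxy bromide or carbene insertion at the congested centre may stall, leaving reduced arene and decomposed diazo compound. The fallback sets out from 23 and changes the bond-forming event to a boron cross-coupling. A Shapiro reaction (n-BuLi, 3.2 equiv, THF/TMEDA, −78 → 0 °C) with trapping of the vinyllithium by 2-isopropoxy-4,4,5,5-tetramethyl-1,3,2-dioxaborolane gives the α-arylvinyl boronate F1. Suzuki–Miyaura coupling of F1 with bromide 14 (Pd(OAc)2, SPhos, K3PO4, toluene/H2O, 90 °C) rejoins the route at 24.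

Further compounds
F1 | step 14 | 2-(1-{4-[(2S,3R)-3-hydroxybutan-2-yl]-2,6-bis(methoxymethoxy)-3-methylphenyl}ethenyl)-4,4,5,5-tetramethyl-1,3,2-dioxaborolane | COCOc1cc([C@H](C)[C@@H](C)O)c(C)c(OCOC)c1C(=C)B1OC(C)(C)C(C)(C)O1
F2 | step 16 | linker epimer of 26, (1R) at the linker | Oc1cc([C@H](C)[C@@H](C)O)c(C)c(O)c1[C@@H](C)c1c(OCc3ccccc3)c(C)c2c(c1OCc4ccccc4)C(=O)[C@H](C)[C@H]2C
F3 | step 20 | tert-butyldimethylsilyl enol ether of 29 (C1'–OSi, C1'=C3') | CC(=O)Oc1cc([C@H](C)[C@@H](C)OC(C)=O)c(C)c(OC(C)=O)c1[C@H](C)c1c(OS(=O)(=O)C(F)(F)F)c(C)c2c(c1OS(=O)(=O)C(F)(F)F)C(O[Si](C)(C)C(C)(C)C)=C(C)[C@H]2C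
F4 | step 20 | keto acid: C8a' carboxylic acid, C4a' bearing (S)-3-oxobutan-2-yl | CC(=O)Oc1cc([C@H](C)[C@@H](C)OC(C)=O)c(C)c(OC(C)=O)c1[C@H](C)c1c(OS(=O)(=O)C(F)(F)F)c(C)c([C@H](C)C(C)=O)c(c1OS(=O)(=O)C(F)(F)F)C(=O)O
F5 | step 20 | threo hydroxy acid: C8a' carboxylic acid, C4a' bearing (2S,3R)-3-hydroxybutan-2-yl | CC(=O)Oc1cc([C@H](C)[C@@H](C)OC(C)=O)c(C)c(OC(C)=O)c1[C@H](C)c1c(OS(=O)(=O)C(F)(F)F)c(C)c([C@H](C)[C@@H](C)O)c(c1OS(=O)(=O)C(F)(F)F)C(=O)O
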